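4 questions stand here: two orders of the flasks and two amounts of target. I reckon them as rates, with every amount a fraction of the charge.

| flask | starting material | coupling partner | free catalyst | added ligand | remark | time |
|---|---|---|---|---|---|---|
| elm | 9 mM | 1.1 equiv | 5 mol% | 0.51 mM | run made earlier |  |
| cedar | 18 mM | 1.1 equiv | 5 mol% | 0.51 mM | run made earlier |  |
| ash | 28 mM | 1.1 equiv | 5 mol% | 0.51 mM | run made earlier |  |
| oak | 10 mM | 1.1 equiv | 5 mol% | 0.28 mM | run made earlier |  |
| Friday's | 10 mM | 0.740 equiv | 5 mol% | 0.80 mM |  | 5.0 min |
| Thursday's | 30 mM | 3.30 equiv | 5 mol% | 0.51 mM |  | 5.0 min |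
| Sunday's | 10 mM | 1.10 equiv | 5 mol% | 0.51 mM |  | 5.0 min |
| Saturday's | 10 mM | 1.10 equiv | 2.5 mol% | 0.12 mM |  | 5.0 min |
| Monday's | 10 mM | 0.740 equiv | 3 mol% | 0.51 mM |  | 5.0 min |
| Tuesday's | 10 mM | 2.20 equiv | 5 mol% | 0.25 mM |  | 5.0 min |

| elm: time / min | elm: target / % | cedar: time / min | cedar: target / % | ash: time / min | ash: target / % | oak: time / min | oak: target / % |
|---|---|---|---|---|---|---|---|
| 0.200 | 0.2 | 0.667 | 3.4 | 0.667 | 5.4 | 0.667 | 3.3 |
| 0.500 | 1.7 | 1.33 | 8.9 | 1.33 | 10.0 | 1.33 | 8.5 |
| 1.00 | 5.4 | 2.00 | 12.7 | 2.00 | 12.0 | 2.00 | 12.7 |
| 2.50 | 13.1 | 2.50 | 15.6 | 2.50 | 14.3 | 2.50 | 14.8 |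

(scatter of a reading: 0.5 percentage points)

* the flasks put in order of amount of target, in percent of the starting material charged, best first, at 5.0 min (Friday's / Thursday's / Sunday's / Saturday's / Monday's / Tuesday's)
* the same order at 40 min (Friday's / Thursday's / Sunday's / Saturday's / Monday's / Tuesday's)
* the amount of target, in percent of the starting material charged of the flask you put first, at 5.0 min
* the amount of target, in percent of the starting material charged of the flask you put last, at 5.0 min



At 5 mol% of free catalyst, the last readings of elm, cedar and ash lie between 13.1% and 15.6% although their charges of starting material differ, so I work in fractions of the charge. Scaling with loading is my assumption, since the earlier runs keep the loading the same. The oak run gains 0.0627 min⁻¹ between its first and last readings. This is my pace, the fraction of the charge turned into target per minute at 5 mol% of free catalyst, that is, the turnover frequency times the loading. Held for 5.0 min, it gives 31.4%.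

I take two readings against it. Within the oak run the pace falls from 0.0784 min⁻¹ to 0.0538 min⁻¹, a reading of 0.687 as a factor. The elm run, with more added ligand and less starting material than the oak run, stands at its last reading at 0.885 of the oak run's amount.

If the oak run's late pace drops by that factor once more for the rest of the time, an oak-like flask holds 24.0% at 5.0 min, less than the held figure. Tuesday's, with 0.25 mM of added ligand against the oak run's 0.28 mM, is my top at that amount. The earlier runs keep the coupling partner at 1.1 equiv, so I give it no factor. Monday's has elm's added ligand and 0.600 of the loading, which gives it 12.8%. Saturday's, with 0.500 of the loading and without elm's factor, gets 12.0%. These two lie too near for this reckoning to part them, so I put Monday's last by judgement, as it has less coupling partner than Saturday's.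

The forecast gives Tuesday's > Sunday's > Thursday's > Friday's > Saturday's > Monday's at 5.0 min and Sunday's > Friday's > Tuesday's > Monday's > Saturday's > Thursday's at 40 min, with 26% for its first flask and 12% for its last, against my 24.0% and 12.8%. Its grounds are that “rate tracks total catalyst and is roughly zero order in substrates”.

The flasks give Tuesday's > Thursday's > Sunday's > Friday's > Saturday's > Monday's at 5.0 min and Tuesday's > Sunday's > Thursday's > Saturday's > Friday's > Monday's at 40 min, with 33.7% in Tuesday's and 11.9% in Monday's.

    catalyst intermediate C → free catalyst + target (k = 0.150 s⁻¹)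
    starting material + target → side product (k = 0.380 M⁻¹ s⁻¹)
    coupling partner + free catalyst → catalyst intermediate A (k = 17.0 M⁻¹ s⁻¹)
    free catalyst + added ligand ⇌ idle complex, settled at all times (K = 2900 M⁻¹)
    starting material + catalyst intermediate A → catalyst intermediate B (k = 58.0 M⁻¹ s⁻¹)
    catalyst intermediate B ⇌ catalyst intermediate C (K = 22.0, k = 0.0580 s⁻¹)

Tuesday's averages 0.0674 min⁻¹, faster than the pace of 0.0627 min⁻¹, and ends 7.7 percentage points above the forecast and 9.7 points above my reckoning. Saturday's, with half the loading, comes to 15.7% by the pace and gives 14.1%. At 2.28 min in Tuesday's, starting material goes into catalyst intermediate B at 3.4 times the rate at which it goes with target into side product. At 5.00 min in Tuesday's that ratio is lower, at 2.9.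

(The numbers in the tables are simulated for substances that don't exist.)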